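**Retrosynthetic overview**

1. The target is the C1 ester of (R)-malic acid with an ω-hydroxylated alkylhomocitric lactone. The last disconnection is that ester C–O bond: hydroxy diacid 15 plus O-trifluoroacetyl-(R)-malic anhydride 17, with no protecting group on the core.
2. Enabling feature (oxolanone locants: C2 = lactone carbonyl, C5 = quaternary carbon, C1′ = side-chain CH): the path C2–C3–C4–C5–C1′–CO2H ends in a carboxyl-level carbon on both sides. Joining these two ends as C=C turns the six carbons into a cyclohex-3-ene, and C5 carries O and CO2H, so it is the α-carbon of a masked 2-hydroxyacrylate.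
3. Key disconnection: that cyclohexene is cut into (E)-tetradeca-11,13-dienyl acetate 7 and (R)-2-tert-butyl-5-methylene-1,3-dioxolan-4-one 11. An auxiliary-controlled, exo-selective Diels–Alder reaction forms C3–C4 and C5–C1′ together and sets both core stereocentres.
4. Unmasking: RuO4 cleavage of the ring alkene gives C2 and the side-chain CO2H; hydrolysis of the dioxolanone gives C5–OH and C5–CO2H; lactonisation follows.
5. Ring order: dioxolanone (auxiliary ring), then spiro cyclohexene (temporary carbocycle, key step), then both are opened, and the γ-lactone, the only ring of the target, is closed last.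

Key step: step 7

Remark: the target is read as (S) at C5 and at C1′ and (R) in the malate unit, the malate being esterified at the carboxyl next to its CHOH.

**Step 1**
Reactants: 1 10-bromodecan-1-ol; 2 lithium acetylide–ethylenediamine complex
Product: 3 dodec-11-yn-1-ol
Conditions: 2 (2.5 equiv), DMSO, 0 °C → rt
Reagents that add atoms: none
Why: SN2 alkylation of lithium acetylide by the primary bromide (terminal alkyne synthesis); the excess covers the equivalent consumed by the free hydroxyl, whose alkoxide is a much poorer nucleophile towards the bromide than the acetylide.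

**Step 2**
Reactants: 3 dodec-11-yn-1-ol
Product: 4 dodec-11-yn-1-yl acetate
Conditions: Ac2O (1.5 equiv), pyridine, DMAP (cat.), CH2Cl2, 0 °C → rt
Reagents that add atoms: acetic anhydride, CC(=O)OC(C)=O
Why: DMAP-catalysed O-acetylation; the acetate is chosen because it is inert to RuO4 in step 8 and is removed without an extra operation by the hydroxide of step 9.

**Step 3**
Reactants: 4 dodec-11-yn-1-yl acetate
Product: 5 (E)-12-(4,4,5,5-tetramethyl-1,3,2-dioxaborolan-2-yl)dodec-11-en-1-yl acetate
Conditions: pinacolborane (1.2 equiv), Cp2Zr(H)Cl (5 mol %), Et3N (10 mol %), neat, 60 °C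
Reagents that add atoms: pinacolborane, B1OC(C)(C)C(C)(C)O1
Why: Zirconium-hydride-catalysed hydroboration of a terminal alkyne is syn and anti-Markovnikov, so the E-alkenylboronate should be the only isomer; the ester is tolerated.

**Step 4**
Reactants: 5 (E)-alkenylboronate; 6 bromoethene
Product: 7 (E)-tetradeca-11,13-dien-1-yl acetate
Conditions: 6 (1 M in THF, 3 equiv), Pd(PPh3)4 (3 mol %), K3PO4 (3 equiv), THF/H2O 10:1, 50 °C, sealed tube
Reagents that add atoms: none
Why: Suzuki–Miyaura alkenyl–alkenyl coupling proceeds with retention at both partners, so the E geometry of 5 is carried into the terminal 1,3-diene.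

**Step 5**
Reactants: 8 (R)-lactic acid
Product: 9 (2R,5R)-2-tert-butyl-5-methyl-1,3-dioxolan-4-one
Conditions: pivalaldehyde (1.5 equiv), p-TsOH·H2O (cat.), H2SO4 (cat.), pentane, reflux with water separator; recrystallisation at low temperature
Reagents that add atoms: pivalaldehyde (2,2-dimethylpropanal), CC(C)(C)C=O
Why: Acid-catalysed acetalisation with azeotropic removal of water; the lactic acid stereocentre places tert-butyl cis to methyl (acetal carbon R), and recrystallisation to diastereomeric purity fixes the enantiopurity of the later dienophile.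

**Step 6**
Reactants: 9 (2R,5R)-2-tert-butyl-5-methyl-1,3-dioxolan-4-one
Product: 11 (R)-2-tert-butyl-5-methylene-1,3-dioxolan-4-one, via bromo acetal 10 (not isolated)
Conditions: NBS (1.1 equiv), AIBN (cat.), CCl4, reflux; filter; then Et3N (1.5 equiv), 0 °C → rt; distillation
Reagents that add atoms: none
Why: Radical (Wohl–Ziegler) bromination at the captodative C5–H followed by E2 loss of HBr towards the methyl group gives the exocyclic alkene; C5 is flattened on purpose while the acetal centre keeps its configuration.

**Step 7**
Reactants: 7 (E)-tetradeca-11,13-dien-1-yl acetate; 11 (R)-2-tert-butyl-5-methylene-1,3-dioxolan-4-one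
Product: 12 10-[(2R,5S,6R)-2-tert-butyl-4-oxo-1,3-dioxaspiro[4.5]dec-7-en-6-yl]decyl acetate
Conditions: 11 (1.5 equiv), BHT (5 mol %), toluene (1 M), sealed tube, 110 °C
Reagents that add atoms: none
Why: Concerted, asynchronous normal-demand [4+2] cycloaddition: the terminal CH2 of the captodative dienophile (largest LUMO coefficient) bonds to the unsubstituted diene terminus, giving the CH2–CH2 bond C9–C10 that becomes C3–C4 of the lactone, while dioxolanone C5 bonds to the alkyl-bearing terminus to give C5–C1′. The closest known reaction type is the thermal Diels–Alder reaction of 2-tert-butyl-5-methylene-1,3-dioxolan-4-one with acyclic (E)-1-substituted dienes and trienes, which gives spiro adducts with the same regio-, exo- and facial sense. The one ring closed is the six-membered carbocycle, formed by suprafacial addition to both components across the s-cis diene; it is a temporary ring and no ring of the target is made here. The spiro carbon (future C5) should become S because the diene must approach the dienophile face anti to the tert-butyl group of the (R)-acetal. C6 (future C1′) should become R because the E geometry of the diene is transferred and the s-cis-locked α-alkylidene carbonyl dienophile reacts through the exo transition state (carbonyl exo, ring oxygen endo), which places the alkyl chain cis to the ring oxygen. The step needs ortho regioselectivity, exo selectivity and facial selectivity, secured in turn by the single alkyl group at the diene terminus together with the captodative polarisation of the dienophile, by the locked s-cis geometry of the dienophile and by the tert-butyl group, while BHT suppresses radical polymerisation of 11.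

**Step 8**
Reactants: 12 spiro adduct
Product: 13 (2S)-12-acetoxy-2-[(2R,4S)-2-tert-butyl-4-(2-carboxyethyl)-5-oxo-1,3-dioxolan-4-yl]dodecanoic acid
Conditions: RuCl3·3H2O (3 mol %), NaIO4 (4.5 equiv), EtOAc/MeCN/H2O 2:2:3, rt
Reagents that add atoms: sodium periodate, [Na+].[O-]I(=O)(=O)=O
Why: RuO4-catalysed oxidative cleavage of the cis-disubstituted ring alkene gives both carboxylic acids directly; the tertiary C–O and its carboxyl are shielded in the acylal, the acetate is inert, and the CH centre is not enolised under these acidic conditions.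

**Step 9**
Reactants: 13 dioxolanone diacid
Product: 15 (2S)-2-[(1S)-1-carboxy-11-hydroxyundecyl]-5-oxooxolane-2-carboxylic acid, via open hydroxy triacid 14 (not isolated)
Conditions: LiOH·H2O (8 equiv), THF/H2O 2:1, rt → 40 °C; then 2 M HCl to pH 1, rt → 50 °C
Reagents that add atoms: lithium hydroxide, [Li+].[OH-]
Why: Saponification opens the activated acylal ester (releasing pivalaldehyde) and the acetate, and on acidification the freed tertiary hydroxyl closes the γ-lactone onto the 2-carboxyethyl arm by 5-exo-trig acyl substitution, the only unstrained lactone available; carboxylate α-centres do not epimerise.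

**Step 10**
Reactants: 16 (R)-malic acid
Product: 17 (3R)-2,5-dioxooxolan-3-yl trifluoroacetate
Conditions: (CF3CO)2O (3 equiv), neat, 0 °C → rt; volatiles removed in vacuo
Reagents that add atoms: trifluoroacetic anhydride, O=C(OC(=O)C(F)(F)F)C(F)(F)F
Why: Trifluoroacetic anhydride acylates the hydroxyl and dehydrates the 1,4-diacid to the five-membered anhydride, the standard activation of malic acid; the stereocentre is not touched.

**Step 11**
Reactants: 15 hydroxy lactone diacid; 17 (3R)-2,5-dioxooxolan-3-yl trifluoroacetate
Product: 19 (2S)-2-[(1S)-1-carboxy-11-{[(2R)-3-carboxy-2-hydroxypropanoyl]oxy}undecyl]-5-oxooxolane-2-carboxylic acid, via trifluoroacetate 18 (not isolated)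
Conditions: 17 (2 equiv), THF, 0 °C → rt; then H2O, rt; reversed-phase chromatography
Reagents that add atoms: none
Why: Uncatalysed alcoholysis of the unsymmetrical anhydride should occur at C2, the carbonyl next to the trifluoroacetoxy-bearing carbon and so the more electrophilic one, as in the standard preparation of malic acid 1-monoesters; the trifluoroacetate is then hydrolysed by water, and no stereocentre is involved.

**Compound list**

1 | 10-bromodecan-1-ol | OCCCCCCCCCCBr | starting material
2 | lithium acetylide–ethylenediamine complex | [Li+].[C-]#C.NCCN | starting material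
3 | dodec-11-yn-1-ol | OCCCCCCCCCCC#C | intermediate
4 | dodec-11-yn-1-yl acetate | CC(=O)OCCCCCCCCCCC#C | intermediate
5 | (E)-12-(4,4,5,5-tetramethyl-1,3,2-dioxaborolan-2-yl)dodec-11-en-1-yl acetate | CC(=O)OCCCCCCCCCC/C=C/B1OC(C)(C)C(C)(C)O1 | intermediate
6 | bromoethene (vinyl bromide) | C=CBr | starting material
7 | (E)-tetradeca-11,13-dien-1-yl acetate | CC(=O)OCCCCCCCCCC/C=C/C=C | intermediate
8 | (R)-lactic acid | C[C@@H](O)C(=O)O | starting material
9 | (2R,5R)-2-tert-butyl-5-methyl-1,3-dioxolan-4-one | C[C@@H]1C(=O)O[C@@H](O1)C(C)(C)C | intermediate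
10 | (2S,5S)-5-bromo-2-tert-butyl-5-methyl-1,3-dioxolan-4-one (Br trans to tert-butyl; acetal carbon spatially unchanged, descriptor changed by priority only) | C[C@]1(Br)C(=O)O[C@@H](O1)C(C)(C)C | intermediate
11 | (R)-2-tert-butyl-5-methylene-1,3-dioxolan-4-one | C=C1O[C@@H](C(C)(C)C)OC1=O | intermediate
12 | 10-[(2R,5S,6R)-2-tert-butyl-4-oxo-1,3-dioxaspiro[4.5]dec-7-en-6-yl]decyl acetate | CC(=O)OCCCCCCCCCC[C@@H]1C=CCC[C@]12O[C@@H](C(C)(C)C)OC2=O | intermediate
13 | (2S)-12-acetoxy-2-[(2R,4S)-2-tert-butyl-4-(2-carboxyethyl)-5-oxo-1,3-dioxolan-4-yl]dodecanoic acid | CC(=O)OCCCCCCCCCC[C@H](C(=O)O)[C@]1(CCC(=O)O)O[C@@H](C(C)(C)C)OC1=O | intermediate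
14 | (1S,2S)-2-hydroxy-1-(10-hydroxydecyl)butane-1,2,4-tricarboxylic acid | OCCCCCCCCCC[C@H](C(=O)O)[C@](O)(C(=O)O)CCC(=O)O | intermediate
15 | (2S)-2-[(1S)-1-carboxy-11-hydroxyundecyl]-5-oxooxolane-2-carboxylic acid | OCCCCCCCCCC[C@H](C(=O)O)[C@]1(C(=O)O)CCC(=O)O1 | intermediate
16 | (R)-malic acid | O=C(O)C[C@@H](O)C(=O)O | starting material
17 | (3R)-2,5-dioxooxolan-3-yl trifluoroacetate | O=C1C[C@@H](OC(=O)C(F)(F)F)C(=O)O1 | intermediate
18 | (2S)-2-[(1S)-1-carboxy-11-{[(2R)-3-carboxy-2-(trifluoroacetoxy)propanoyl]oxy}undecyl]-5-oxooxolane-2-carboxylic acid | O=C(O)C[C@@H](OC(=O)C(F)(F)F)C(=O)OCCCCCCCCCC[C@H](C(=O)O)[C@]1(C(=O)O)CCC(=O)O1 | intermediate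
19 | (2S)-2-[(1S)-1-carboxy-11-{[(2R)-3-carboxy-2-hydroxypropanoyl]oxy}undecyl]-5-oxooxolane-2-carboxylic acid | O=C(O)C[C@@H](O)C(=O)OCCCCCCCCCC[C@H](C(=O)O)[C@]1(C(=O)O)CCC(=O)O1 | target

**Step count and risks**

Total step count: 11. Longest linear sequence: 8 steps (1, 2, 3, 4, 7, 8, 9, 11).

Steps most likely to fail:

Step 7. The unactivated diene needs a temperature at which radical polymerisation of the captodative dienophile competes, and with an acyclic diene the exo/endo and ortho/meta preferences may erode. The fallback replaces the cycloaddition by an aldol construction of C5–C1′, the bond of the presumed biosynthetic condensation of 2-oxoglutarate with a fatty acyl thioester. It sets out from 4 and comes back at 15. Hydroboration of 4 with dicyclohexylborane and NaBO3 oxidation would give 12-oxododecyl acetate F1. NaClO2 oxidation would give 12-acetoxydodecanoic acid F2, and EDC/DMAP coupling with 2-methylpropane-2-thiol would give S-tert-butyl 12-acetoxydodecanethioate F3. Soft enolisation (Me3SiOTf, Et3N) would give 12-(tert-butylsulfanyl)-12-(trimethylsilyloxy)dodec-11-en-1-yl acetate F4. F4 would be added to dimethyl 2-oxoglutarate with the bis(oxazoline) copper catalyst [Cu((S,S)-t-Bu-box)](OTf)2 in THF at −78 °C (chelated keto ester, syn-selective Mukaiyama aldol, ligand antipode chosen for the (S)-carbinol; acidic desilylation). This would give dimethyl (2S)-2-[(2S)-12-acetoxy-1-(tert-butylsulfanyl)-1-oxododecan-2-yl]-2-hydroxypentanedioate F5. LiOH/H2O2 and then HCl, as in step 9, would hydrolyse the thioester, both methyl esters and the acetate and close the lactone to 15.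

Step 11. The alcohol may attack the distal carbonyl of the anhydride, the trifluoroacetyl group may transfer to the primary alcohol, or the anhydride may exchange with the vicinal diacid of 15 and give oligomeric esters. The fallback fixes the regiochemistry in the building block and protects the core as benzyl esters. It sets out from 15 and comes back at 19. BnBr/KHCO3 in DMF would give benzyl (2S)-2-[(1S)-1-(benzyloxycarbonyl)-11-hydroxyundecyl]-5-oxooxolane-2-carboxylate F6, the alcohol staying free. Appel iodination (I2, PPh3, imidazole) would give benzyl (2S)-2-[(1S)-1-(benzyloxycarbonyl)-11-iodoundecyl]-5-oxooxolane-2-carboxylate F7. Nitrous acid deamination of commercial D-aspartic acid 4-benzyl ester (NaNO2, aqueous H2SO4, retention through the α-lactone) would give (2R)-4-(benzyloxy)-2-hydroxy-4-oxobutanoic acid F8. Its caesium salt (Cs2CO3, DMF) would displace the iodide of F7 to give the tribenzyl ester of the target F9, and hydrogenolysis (H2, Pd/C, EtOAc) would release 19.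

Step 8. RuO4 may over-oxidise (attack at the acetal C–H or degradation beyond the diacid), or the oxidation may stall at the aldehyde stage in the biphasic medium. The fallback is a stepwise cleavage that sets out from 12 and comes back at 13. Ozonolysis (O3, CH2Cl2, −78 °C; PPh3) would give (11S)-11-[(2R,4S)-2-tert-butyl-5-oxo-4-(3-oxopropyl)-1,3-dioxolan-4-yl]-12-oxododecyl acetate F10, which would be oxidised at once with NaClO2/NaH2PO4/2-methylbut-2-ene in t-BuOH/H2O to 13.

**Further compounds**

F1 | step 7 | 12-oxododecyl acetate | CC(=O)OCCCCCCCCCCCC=O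
F2 | step 7 | 12-acetoxydodecanoic acid | CC(=O)OCCCCCCCCCCCC(=O)O
F3 | step 7 | S-tert-butyl 12-acetoxydodecanethioate | CC(=O)OCCCCCCCCCCCC(=O)SC(C)(C)C
F4 | step 7 | 12-(tert-butylsulfanyl)-12-(trimethylsilyloxy)dodec-11-en-1-yl acetate | CC(=O)OCCCCCCCCCC/C=C(/O[Si](C)(C)C)SC(C)(C)C
F5 | step 7 | dimethyl (2S)-2-[(2S)-12-acetoxy-1-(tert-butylsulfanyl)-1-oxododecan-2-yl]-2-hydroxypentanedioate | CC(=O)OCCCCCCCCCC[C@H](C(=O)SC(C)(C)C)[C@](O)(C(=O)OC)CCC(=O)OC
F6 | step 11 | benzyl (2S)-2-[(1S)-1-(benzyloxycarbonyl)-11-hydroxyundecyl]-5-oxooxolane-2-carboxylate | OCCCCCCCCCC[C@H](C(=O)OCc1ccccc1)[C@]1(C(=O)OCc2ccccc2)CCC(=O)O1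
F7 | step 11 | benzyl (2S)-2-[(1S)-1-(benzyloxycarbonyl)-11-iodoundecyl]-5-oxooxolane-2-carboxylate | ICCCCCCCCCC[C@H](C(=O)OCc1ccccc1)[C@]1(C(=O)OCc2ccccc2)CCC(=O)O1
F8 | step 11 | (2R)-4-(benzyloxy)-2-hydroxy-4-oxobutanoic acid | O=C(OCc1ccccc1)C[C@@H](O)C(=O)O
F9 | step 11 | tribenzyl ester of 19 | O=C(OCc1ccccc1)C[C@@H](O)C(=O)OCCCCCCCCCC[C@H](C(=O)OCc1ccccc1)[C@]1(C(=O)OCc2ccccc2)CCC(=O)O1
F10 | step 8 | (11S)-11-[(2R,4S)-2-tert-butyl-5-oxo-4-(3-oxopropyl)-1,3-dioxolan-4-yl]-12-oxododecyl acetate | CC(=O)OCCCCCCCCCC[C@H](C=O)[C@]1(CCC=O)O[C@@H](C(C)(C)C)OC1=O
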